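**Assumptions**
- The target SMILES has no stereocentres. I take it as achiral, with the para-phenylene ring flipping freely, so "single enantiomer" is trivially met and no stereocontrol is needed.
- Compound 7 (4,4-diethoxybutyl-triphenylphosphonium bromide) is available commercially. If not, it is one step from 4-bromobutanal diethyl acetal and PPh3.

**Retrosynthetic overview**
1. The 15-membered meta,para-diaryl ether macrocycle is closed last, by a macrocyclic Melpolder–Heck reaction of an aryl bromide with a terminal secondary allylic alcohol. This forms the C1–aryl bond and the C3 ketone together, so the diaryl ether is never macrocyclised.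
2. The allylic alcohol comes from vinylMgBr addition to an aldehyde. That aldehyde comes from acetal hydrolysis, diimide reduction and Wittig olefination of a diaryl ether benzaldehyde.
3. The acyclic diaryl ether comes from a chemoselective (C–I over C–Br) Ullmann coupling of 2,4-dihydroxy-3-methoxybenzaldehyde with 4-bromo-2-iodoanisole.
4. The pyrogallol-type ring B is differentiated from 2,3,4-trihydroxybenzaldehyde by regioselective benzylation, methylation and debenzylation. Both aromatic rings pre-exist, and the macrocycle forms last.

---

**Step 1**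
Reactants: 1 (2,3,4-trihydroxybenzaldehyde)
Product: 2 (4-benzyloxy-2,3-dihydroxybenzaldehyde)
Conditions: BnBr, NaHCO3, KI (cat.), MeCN, 80 °C
Reagents that add atoms: benzyl bromide, BrCc1ccccc1
Why: The 4-OH is the most acidic (para to CHO) and the 2-OH is chelated to the aldehyde, so Williamson O-benzylation is regioselective at C4.

**Step 2**
Reactants: 2
Product: 3 (4-benzyloxy-2-hydroxy-3-methoxybenzaldehyde)
Conditions: MeI (1.2 equiv), K2CO3, DMF, rt to 40 °C
Reagents that add atoms: iodomethane, CI
Why: The free 3-OH is more nucleophilic than the H-bonded 2-OH, so Williamson O-methylation gives the 3-OMe selectively.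

**Step 3**
Reactants: 3
Product: 4 (2,4-dihydroxy-3-methoxybenzaldehyde)
Conditions: H2 (1 atm), 10% Pd/C, EtOAc/MeOH, rt, short reaction time
Reagents that add atoms: none
Why: Hydrogenolysis of the benzyl ether unmasks the 4-OH, while the chelated aryl aldehyde survives mild conditions.

**Step 4**
Reactants: 4; 5 (4-bromo-2-iodoanisole)
Product: 6 (4-(5-bromo-2-methoxyphenoxy)-2-hydroxy-3-methoxybenzaldehyde)
Conditions: CuI (10 mol %), N,N-dimethylglycine (30 mol %), Cs2CO3, dioxane, 90 °C
Reagents that add atoms: none
Why: Ullmann-type diaryl ether synthesis reacts at C–I and leaves C–Br intact, and the acidic 4-phenoxide reacts in preference to the chelated 2-OH. The Br ends up para to OMe and meta to the new ether oxygen, as ring A of the target requires.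

**Step 5**
Reactants: 6; 7 (4,4-diethoxybutyl-triphenylphosphonium bromide)
Product: 8 (Z/E 5,5-diethoxypent-1-enyl arene)
Conditions: 7 (2.5 equiv), KOtBu (3.6 equiv), THF, 0 °C to rt
Reagents that add atoms: none (the phosphonium 7 is the numbered reactant)
Why: Wittig olefination with an unstabilised ylide adds C6–C3, with C3 as a masked aldehyde. The extra base covers the phenol, and no stereocentre is formed.

**Step 6**
Reactants: 8
Product: 9 (saturated diethyl acetal, 2-hydroxy-3-methoxy-4-aryloxy-1-(5,5-diethoxypentyl)benzene)
Conditions: TsNHNH2 (8 equiv), NaOAc, DME/H2O 1:1, 85 °C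
Reagents that add atoms: none (diimide delivers only H2)
Why: Diimide reduction saturates the styrenyl C=C without touching the Ar–Br, which Pd/H2 would hydrodebrominate. The buffer keeps the acetal intact.

**Step 7**
Reactants: 9
Product: 10 (5-arylpentanal)
Conditions: 2 M HCl, THF, rt
Reagents that add atoms: water, O
Why: Acid-catalysed acetal hydrolysis gives the free aldehyde; the aryl ethers, aryl bromide and phenol are unaffected.

**Step 8**
Reactants: 10
Product: 11 (1-aryl-hept-6-en-5-ol, i.e. C=CC(O)CCCC-aryl)
Conditions: vinylMgBr (3.5 equiv), THF, −78 °C to 0 °C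
Reagents that add atoms: vinylmagnesium bromide, C=C[Mg]Br
Why: Grignard 1,2-addition to the aldehyde gives the allylic alcohol; one equivalent is consumed by the phenol and the Ar–Br survives at low temperature. The new carbinol stereocentre is racemic and is destroyed in step 9, so it does not matter.

**Step 9**
Reactants: 11
Product: 12 (juglanin A)
Conditions: Pd(OAc)2 (20 mol %), P(o-tol)3 (40 mol %), Bu4NCl, NaHCO3, DMF, 100 °C, substrate added by syringe pump over 10 h to about 3 mM
Reagents that add atoms: none
Why: This is a macrocyclic Melpolder–Heck reaction: ArPd adds to the terminal CH2 (endo mode), and β-H elimination toward the carbinol C–H gives an enol that tautomerises to the C3 ketone, forming Ar–CH2CH2C(=O)– directly. High dilution favours cyclisation, and there is no stereochemistry to set.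

---

**Compound list**

| No. | Name | SMILES | Role |
|---|---|---|---|
| 1 | 2,3,4-trihydroxybenzaldehyde | O=Cc1ccc(O)c(O)c1O | starting material |
| 2 | 4-benzyloxy-2,3-dihydroxybenzaldehyde | O=Cc1ccc(OCc2ccccc2)c(O)c1O | intermediate |
| 3 | 4-benzyloxy-2-hydroxy-3-methoxybenzaldehyde | O=Cc1ccc(OCc2ccccc2)c(OC)c1O | intermediate |
| 4 | 2,4-dihydroxy-3-methoxybenzaldehyde | O=Cc1ccc(O)c(OC)c1O | intermediate |
| 5 | 4-bromo-2-iodoanisole | COc1ccc(Br)cc1I | starting material |
| 6 | 4-(5-bromo-2-methoxyphenoxy)-2-hydroxy-3-methoxybenzaldehyde | O=Cc1ccc(Oc2cc(Br)ccc2OC)c(OC)c1O | intermediate |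
| 7 | (4,4-diethoxybutyl)triphenylphosphonium bromide | CCOC(CCC[P+](c1ccccc1)(c1ccccc1)c1ccccc1)OCC.[Br-] | starting material |
| 8 | 5,5-diethoxypent-1-enyl diaryl ether (Z/E) | CCOC(CCC=Cc1ccc(Oc2cc(Br)ccc2OC)c(OC)c1O)OCC | intermediate |
| 9 | saturated diethyl acetal | CCOC(CCCCc1ccc(Oc2cc(Br)ccc2OC)c(OC)c1O)OCC | intermediate |
| 10 | 5-arylpentanal | O=CCCCCc1ccc(Oc2cc(Br)ccc2OC)c(OC)c1O | intermediate |
| 11 | allylic alcohol (racemic) | C=CC(O)CCCCc1ccc(Oc2cc(Br)ccc2OC)c(OC)c1O | intermediate |
| 12 | juglanin A (achiral) | COc1ccc2cc1Oc1ccc(c(O)c1OC)CCCCC(=O)CC2 | target |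

**Total steps:** 9. **Longest linear sequence:** 9 (1 → 2 → 3 → 4 → 6 → 8 → 9 → 10 → 11 → 12; the steps are 1, 2, 3, 4, 5, 6, 7, 8, 9).

**Three steps most likely to fail**
1. **Step 9, macrocyclic Heck.** Oligomerisation, styrenyl (non-ketone) Heck product, or Pd–H isomerisation to the ethyl ketone could compete.
   - Fallback: close the 15-membered ring at the diaryl ether instead. Make the acyclic Ar–CH2CH2C(=O)(CH2)4–Ar′ ketone with a boronic acid on ring A and a free phenol on ring B, then do an intramolecular Chan–Lam or Ullmann macro-etherification.
2. **Step 4, Ullmann coupling.** The salicylaldehyde-type phenol may chelate copper and stall the coupling, or the coupling may be unselective between the 4-OH and 2-OH.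
   - Fallback: use a Chan–Lam coupling of 4 with 5-bromo-2-methoxyphenylboronic acid (Cu(OAc)2, pyridine, air). This is a different mechanism and coupling partner and does not rely on the C–I bond.
3. **Step 5, Wittig on the phenolic aldehyde.** The phenoxide-aldehyde is a poor electrophile toward the unstabilised ylide, so yields may be low.
   - Fallback: protect the 2-OH as its MOM ether (MOMCl, iPr2NEt) before the Wittig, and remove MOM together with the acetal in step 7 using HCl/MeOH.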